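(The numbers in the tables are simulated for substances that don't exist, noise included.)

Work in odds. I call O the starting material reacted over the starting material left, and I read both O and the charges as logarithms, in powers of ten.

the same everywhere: starting material 0.090 M
- alpha: reagent 0.081 M (fed, over 5.0 min); second substrate 0.045 M; run made earlier; the fed solution adds 0.20 times the starting volume
- zeta: reagent 0.081 M (fed, over 5.0 min); second substrate 0.18 M; run made earlier; the fed solution adds 0.20 times the starting volume
- epsilon: reagent 0.16 M (fed, over 5.0 min); second substrate 0.090 M; run made earlier; the fed solution adds 0.20 times the starting volume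
- flask: reagent 0.0810 M (fed, over 5.0 min); second substrate 0.0900 M; the fed solution adds 0.20 times the starting volume; time 4.0 h

The flask's second substrate, 0.0900 M, stands midway on a log scale between the alpha and zeta charges, and those two runs carry the flask's reagent charge, so their logarithms of O can be averaged.

- alpha (time / h: starting material / %, target / %, isomer of the product / %): 0.250: 88.7, 7.8, 6.1; 0.417: 86.5, 7.6, 5.2; 0.667: 87.5, 5.6, 7.0; 0.833: 88.1, 6.4, 5.2; 1.33: 86.9, 7.0, 6.9; 2.00: 86.9, 6.6, 6.4; 3.00: 87.7, 4.8, 6.2
- zeta (time / h: starting material / %, target / %, isomer of the product / %): 0.250: 89.9, 5.0, 4.6; 0.417: 91.1, 5.1, 5.4; 0.667: 88.9, 6.6, 4.3; 0.833: 89.2, 3.9, 5.9; 1.33: 87.9, 6.3, 5.0; 2.00: 89.2, 5.9, 6.3; 3.00: 88.4, 5.9, 5.4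
- epsilon (time / h: starting material / %, target / %, isomer of the product / %): 0.667: 79.2, 10.5, 8.5; 1.33: 79.1, 11.9, 9.4; 2.00: 78.7, 13.1, 9.1; 2.50: 78.0, 11.4, 9.8; 3.00: 78.2, 10.7, 10.6

(scatter of a reading: 1 percentage point)

- every charge counts on the volume at the start, and the solution that is fed holds the whole dose
- the reaction counts as stopped when no species that holds the starting material changes by six tenths of a point or more over the second half of the time

* the state of affairs at 4.0 h: stopped, and by what, or still going (forward and back rates have come level / all of the starting material has reacted / it is still moving / the reagent has run out first)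
* conversion of starting material at 4.0 h
* amount of target at 4.0 h, in percent of the starting material charged
* amount of isomer of the product at 4.0 h, in percent of the starting material charged

In alpha, zeta and epsilon the starting material shows no trend beyond the scatter from the first sample on, so I average each run. Conversion comes to 12.5% in alpha, 10.8% in zeta and 21.4% in epsilon. So I expect O = 0.131 in the flask, a conversion of 11.6%.

Epsilon has twice the flask's reagent and O = 0.272, which gives 1.07 for n, the slope of log O against log reagent charge. A slope near one fits level forward and back rates (equilibrium) between starting material + reagent and the target with its isomer, with free reagent near its charge, but a reagent used up in a fixed share fits too. A subtraction leans my way, though it assumes that second substrate is the one other taker of reagent: in alpha, if each second substrate took one reagent, that and the starting material reacted hold 0.0563 M, less than the 0.081 M fed. So I expect level rates, with reagent left.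

The forecast differs on the end: the reagent has run out first, with conversion 11.8%, target 6.1% and isomer of the product 5.7%, holding that “An equilibrium would rise more like the square root of the dose”.

The flask gives: forward and back rates have come level, with conversion 11.9%, target 6.42% and isomer of the product 5.52%.

    starting material + reagent ⇌ target (K = 1.40 M⁻¹, k = 0.0220 M⁻¹ s⁻¹)
    second substrate + reagent ⇌ second product (K = 1.80 M⁻¹, k = 0.0180 M⁻¹ s⁻¹)
    target ⇌ isomer of the product (K = 0.860, k = 0.0280 s⁻¹)

In the flask, the half-life of starting material by its forward step alone, 0.11 h with whole charges present, is shorter than the 4.0 h allowed. The flask holds 88.1% of its starting material at 2.00 h and 88.1% at 4.00 h, with 77% of its reagent left. Its O is 0.136, and carrying that with n to the neighbour charged with 0.032 M of reagent gives O = 0.0504, a conversion of 4.80%. That neighbour stands at 5.01%.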